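Start from 1200, the fast step's constant times the nucleophile charged in dusk, far above 1, and decide what to change in the next run.

    electrophile + nucleophile ⇌ acid set free + product (K1 = 17, k1 = 0.032 L mol⁻¹ min⁻¹)
    nucleophile + acid set free ⇌ protonated nucleophile, settled at all times (K2 = 640 L mol⁻¹)
    2 nucleophile → homo dimer (k3 = 0.024 L mol⁻¹ min⁻¹)

| flask | electrophile | nucleophile | time |
|---|---|---|---|
| summer | 1.5 M | 2.00 equiv | 50 min |
| spring | 1.5 M | 1.60 equiv | 50 min |
| dusk | 1.5 M | 1.20 equiv | 50 min |

- part of the electrophile that has reacted at the end, summer
- part of the electrophile that has reacted at the end, spring
- part of the electrophile that has reacted at the end, dusk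
- what raising the equivalents of nucleophile from its lowest to its highest value here does to the part of the electrophile that has reacted (changes below 5 percentage points count as none) (no change / it falls / it rises)

- where a step has two of a species, its rate is k times that concentration squared, and two are used at each turn
- run time (summer): 50 min

Reckon with the fast step at balance. With that product far above 1, acid set free passes to protonated nucleophile as it forms, so each turn of the coupling costs 2 nucleophile, and each turn of the dimer step costs 2 as well. Write A for electrophile, B for free nucleophile, e for the equivalents charged, and S = 1.50, twice the dimer constant over the coupling constant, a selectivity factor. Dividing the two rates gives dB/dA = 2 + S·B/A. Integrated from the charge down to B = 0, this gives the part of the electrophile reacted as Y = 1 − [2/(2 + (S − 1)e)]^(1/(S − 1)).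

Assume that each flask comes close to that end point within the run; this is an assumption of the reckoning, not a result. Y then reads 55.6% for summer, 49.0% for spring and 40.8% for dusk. Going from dusk to summer gains 15 percentage points, more than the margin of 5 points, so the trend reads it rises. For the next run, change the nucleophile charge and leave the time as it is.

The forecast, with numbers of its own, gives 54.5% for summer, 48% for spring and 40% for dusk, and says it rises, on the grounds that “extra nucleophile simply raises that ceiling”.

The simulation gives 53.7% in summer, 47.7% in spring and 40.1% in dusk: it rises, by 14 points. In summer the answer moves by 5 points at 2.41 equiv of nucleophile, or at 392 min of time. Use S on one further flask, spring with 0.960 equiv of nucleophile: Y gives 35.0%, and that flask gave 34.6%.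

The constants used here come from no measurement; the rest is arithmetic.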